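The runs are simulated on assumed constants, noise included.

Two questions stood for one flask, the zeta run carried on: how much of isomer plus target is isomer at the early time, and how much at the latest time.

| flask | solid substrate | remark | time |
|---|---|---|---|
| zeta | 0.45 M | the very flask that is asked about, followed so far |  |
| beta | 0.30 M | run made earlier |  |
| flask | 0.45 M |  | 6.0 min |

| run | time / min | isomer of the product / % | target / % |
|---|---|---|---|
| zeta | 0.333 | 2 | 14 |
| zeta | 0.833 | 15 | 21 |
| zeta | 1.50 | 26 | 31 |
| zeta | 2.50 | 36 | 41 |
| beta | 0.333 | 4 | 14 |
| beta | 0.833 | 15 | 22 |
| beta | 2.00 | 35 | 33 |
| beta | 4.00 | 48 | 39 |

(each reading ± 2 percentage points)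

- share of isomer of the product in isomer of the product plus target at 5.0 s
- share of isomer of the product in isomer of the product plus target at 6.0 min

- given per volume of solution although it is solid: solid substrate
- at the start none of the solid substrate is in solution

1. For the early time I pooled the first readings of both runs, which put the share of isomer at 17.6%; taking the share as growing from zero in proportion to time, I scaled it to 5.0 s and got 4.42%.
2. For the latest time, the last two beta readings gave 68.4% as the marginal share, the part of freshly formed isomer plus target that is isomer, usually called the instantaneous selectivity.
3. In the beta run, the part of the charge that was neither isomer nor target fell at 0.450 /min, so I expected isomer plus target to reach 94.7% of the charge at 6.0 min.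
4. Adding the new product at the marginal share to the last beta reading gave 56.3%.
5. That base was the weak link, since it was one pair of readings from the other run, so I restarted from the last zeta reading, got 50.8%, and committed to the mean, 53.5%.
6. The forecast said 5% at the early time and 52% at the latest time, holding that by then “the share should be near its plateau”, against my 4.42% and 53.5%.

The flask gave 6.09% at the early time and 54.8% at the latest time.

    solid substrate ⇌ starting material, rate k1*(cs1 - [starting material]) while solid is left; crystals form when [starting material] > cs1 (solubility = 0.270 M, k = 1.29 /s)
    starting material → target (k = 0.0142 /s)
    target ⇌ isomer of the product (K = 2.10, k = 9.53 × 10⁻⁴ /s)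
    other conformer → isomer of the product (k = 0.00682 /s)
    starting material ⇌ other conformer (K = 2.50, k = 0.0623 /s)

Between 3.00 min and 6.00 min isomer in the flask rose from 40.3% to 52.6% and target from 39.9% to 43.3%, a marginal share of 78.1%. For the neighbour flask with 0.18 M of solid substrate, adding new product at 68.4% to the last beta reading, up to that flask's final isomer plus target, gives 56.4%. At 6.00 min that neighbour flask held isomer at 52.7% and target at 43.3%, a share of 54.9%.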